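The rate constants are assumed; no experiment stands behind them.

I looked first for a leftover: how much reagent stays in each flask once the starting material has gone?

    starting material + reagent → intermediate A (k1 = 13 M⁻¹ s⁻¹)
    intermediate A ⇌ intermediate B (K2 = 0.66, k2 = 0.14 s⁻¹)
    starting material + reagent → intermediate C (k3 = 52 M⁻¹ s⁻¹)
    reagent + intermediate C → target (k4 = 13 M⁻¹ s⁻¹)
    intermediate C ⇌ intermediate D (K5 = 1.9, k5 = 2.4 s⁻¹)
    reagent + intermediate D → side product A (k6 = 69 M⁻¹ s⁻¹)
    starting material + intermediate B → side product B (k7 = 28 M⁻¹ s⁻¹)

| setting | red | ochre | violet | blue | amber |
|---|---|---|---|---|---|
| starting material | 0.50 mM | 1.0 mM | 2.0 mM | 4.0 mM | 8.0 mM |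
| reagent | 6.00 mM | 6.00 mM | 6.00 mM | 6.00 mM | 6.00 mM |
| time | 25 s | 25 s | 25 s | 25 s | 25 s |

- [target] at the end for red, ochre, violet, blue, amber, in this order
- the shape of the row from first to last (hardly changes / rises, then falls / falls all the way / falls, then rises / rises all the way)

- percent here means starting material units held: one side product B counts as two
- "hardly changes" means that all values lie within two and a half points (for a concentration: within two and a half percent of the largest)
- run time (red): 25 s

I turned the question round. For the row to rise all the way, I supposed, the amber flask needed reagent for its whole charge. So I counted what one unit of starting material costs in reagent. Either route from starting material takes one reagent. The route through intermediate C takes a second, to target or, by way of intermediate D, to side product A. The routes share the same partners, so their constants split them. I ignored the loss to side product B.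

share through intermediate C = 52 M⁻¹ s⁻¹ / (13 M⁻¹ s⁻¹ + 52 M⁻¹ s⁻¹) = 80.0%

reagent cost per unit = one + share = 1.80

I called the charge of starting material that uses up c(reagent) exactly the break-even charge:

break-even charge = c(reagent) / cost = 3.33 mM

Equal routes were my zero. They gave a cost of 1.50 and a break-even charge of 4.00 mM. The route through intermediate C is faster, so the break-even charge came lower. At a cost of one, the break-even charge equals the reagent charge of 6.00 mM, which is still less than the amber charge of 8.0 mM. So I expected reagent to become the limiting reagent above 3.33 mM, and I expected the row to turn near there. My reckoning gave the turn, not the target values.

The forecast gave 0.045 mM, 0.088 mM, 0.165 mM, 0.19 mM and 0.105 mM, with the shape rises, then falls. For the fall at the top end, its grounds were that each “unit on the main path costs two reagents”.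

The simulation gave 0.0455 mM, 0.0889 mM, 0.165 mM, 0.217 mM and 0.144 mM, with the shape rises, then falls and a turn read at 3.6 mM. Blue and amber came out higher than the forecast. The amber flask stood at 2.40 times the break-even charge and kept 0.0188% of its reagent charge at the end. Reagent consumption was part of the reason for its low target: without that consumption, target reached 0.736 mM instead of 0.144 mM. In the red flask, the conversion of intermediate C into intermediate D and the conversion of reagent + intermediate D into side product A acted together to hold target down: without the first, target reached 0.313 mM instead of 0.0455 mM, and without the second, 0.169 mM. Below break-even, my reckoning put the reagent left, as a fraction of its own charge, at one minus the charge of starting material over break-even. For the violet flask that gave 40.0%, and after 250 s it held 40.3% of its reagent.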